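The numbers in the tables are simulated with constants of no real substance, and the scatter is random.

Product is slow to arrive: the feed of partner ends at 1.5 h, yet at 2.50 h the noon run reads 31.9% of its starting material as product. The decision is whether the next flask, noon's charge with 25.0 mM of scavenger, is the change worth making, or whether partner is what to move.

| setting | autumn | noon | summer | flask |
|---|---|---|---|---|
| starting material | 25 mM | 25 mM | 38 mM | 25 mM |
| partner | 22.5 mM (fed, over 1.5 h) | 22.5 mM (fed, over 1.5 h) | 22.5 mM (fed, over 1.5 h) | 22.5 mM (fed, over 1.5 h) |
| protic impurity | 5 mM | 5 mM | 5 mM | 5.00 mM |
| scavenger | 12 mM | 19 mM | 25 mM | 25.0 mM |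
| initiator | 1.2 mM | 1.2 mM | 1.2 mM | 1.2 mM |
| remark | run made earlier | run made earlier | run made earlier |  |
| time |  |  |  | 3.0 h |

| run | time / h | product / % |
|---|---|---|
| autumn | 0.200 | 2.2 |
| autumn | 0.333 | 4.0 |
| autumn | 0.500 | 8.1 |
| autumn | 0.833 | 15.5 |
| autumn | 1.33 | 24.8 |
| autumn | 2.50 | 31.7 |
| noon | 0.200 | 1.9 |
| noon | 0.333 | 4.5 |
| noon | 0.500 | 8.4 |
| noon | 0.833 | 15.5 |
| noon | 1.33 | 24.5 |
| noon | 2.50 | 31.9 |
| summer | 0.200 | 1.1 |
| summer | 0.333 | 2.6 |
| summer | 0.667 | 8.4 |
| summer | 1.33 | 18.6 |
| summer | 2.50 | 25.3 |

(each reading ± 0.3 percentage points)

- percentages count the starting material that a species holds: one ended chains counts as two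
- released group is meant together with its idle adduct
- the numbers in the tables scatter with a standard deviation of 0.3 percentage points
- steps that have been proposed: starting material + second chain carrier -> released group + first chain carrier; starting material + initiating radical -> capped initiator + first chain carrier; starting material + released group <-> idle adduct; starting material + protic impurity -> quenched substrate; partner -> decomposed reagent; 2 first chain carrier -> ended chains; scavenger + released group -> scavenged by-product; partner + first chain carrier <-> product + second chain carrier; initiator -> 2 initiating radical
- the reaction counts as stopped when no species that holds the starting material changes by six tenths of a point or more over the second half of the time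

* the state of affairs at 3.0 h: stopped, and by what, or still going (the partner has run out first / forward and back rates have come level / all of the starting material has reacted / it is still moving)
* how much product there is at 3.0 h, in percent of the starting material charged

Divide the mean rate of product up to the last reading by the mean rate of partner supplied over the same span, and the span cancels. In the noon run the partner charged is 0.900 of the starting material, so the reading over that fraction gives 0.354. This is the partner yield, product made per partner charged; the usual term is reagent efficiency. The autumn run, with 12 mM of scavenger against noon's 19 mM, gives 0.352, and the two last readings differ by 0.2 percentage points against a scatter of 0.3 points. The summer run, at 0.592 partner per starting material, reads 0.427, higher than noon's. So you expect the flask to repeat noon, 31.9% at 2.50 h, and you look to the partner ratio for the next change. That figure stops short of 3.0 h. The forecast, for 3.0 h, says 32.3%, and it says it is still moving, on the ground that “between 1.5 h (about 28%) and 3.0 h the product still rises about 4 points, more than 0.6”.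

The flask gives 32.4% at 3.0 h: it is still moving.

    starting material + second chain carrier → released group + first chain carrier (k = 21000 L mol⁻¹ s⁻¹)
    starting material + initiating radical → capped initiator + first chain carrier (k = 1.90 × 10⁵ L mol⁻¹ s⁻¹)
    starting material + released group ⇌ idle adduct, settled at all times (K = 4600 L mol⁻¹)
    starting material + protic impurity → quenched substrate (k = 1.90 L mol⁻¹ min⁻¹)
    partner → decomposed reagent (k = 0.0240 min⁻¹)
    2 first chain carrier → ended chains (k = 5.00 × 10⁸ L mol⁻¹ s⁻¹)
    scavenger + released group → scavenged by-product (k = 1.30 L mol⁻¹ min⁻¹)
    partner + first chain carrier ⇌ product + second chain carrier (K = 0.970, k = 39000 L mol⁻¹ s⁻¹)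
    initiator → 2 initiating radical (k = 0.00510 min⁻¹)

The flask's partner yield is 0.360, close to noon's. Carried to the neighbour flask with 13 mM of partner, 0.520 of the starting material, that noon yield gives 18.4%, while the summer yield gives 22.2%. The neighbour flask stands at 22.7% at 3.0 h, a partner yield of 0.437, with 31.5% of its starting material still there.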